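The bicycle (numbering: C1 quaternary CMe, C2 OAc, C4 carbinol, C5 fusion CH, C6 OAng, C8=C9, C10 OBz) is cut at C4–C5 and C1–C2, which reduces it to the seven-membered ring alone. The key step exploits the α-methyl enone C10(=O)–C1(Me)=C5 that sits next to the C6 oxygen inside that ring: a masked isobutyryl anion adds to C5 and the resulting C1 enolate captures acetaldehyde, so both ring-fusion stereocentres and every carbon of the five-membered ring arrive in one operation. The precursor is (S)-5-silyloxy-3,7-dimethylcyclohepta-2,6-dienone, already carrying C6–C10, the C8=C9 alkene and both oxygens. Aldol closure of C3–C4, two stereocontrolled reductions and three acylations complete the target.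

Key step: step 9

Remarks on the design

- Numbering (daucane locants, used for all bicyclic names): five-membered ring C1–C5, seven-membered ring C1, C5–C10; C3 and C7 are CH2, C4 carries OH and isopropyl, C8 carries methyl. The target is (1R,2S,4R,5S,6S,10S). C1–CH3, C4–OH and C10–OBz lie on one face; C2–OAc, C4–i-Pr, C5–H and C6–O lie on the other, so the ring fusion is trans.
- C10 and C6 must be cis across C1=C5 for the seven-membered ring to close, so the enoate of step 4 has to be Z. An ordinary E-selective phosphonopropionate would give a triene that cannot cyclise; the bis(trifluoroethyl) phosphonate is used instead.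
- The C6 stereocentre is bought as methyl (S)-glycidate. Its ester carbon is already at the oxidation level needed for C5, and no benzyl ether has to be removed beside the 1,1-disubstituted alkene.
- Assumption: the acetaldehyde-derived carbinol centre of 18 is formed without useful control and is written without a descriptor; both epimers converge at 19.

Step 1
Reactants: 1 methyl (S)-glycidate; 2 isopropenylmagnesium bromide
Product: 3 methyl (2S)-2-hydroxy-4-methylpent-4-enoate
Conditions: CuI (10 mol%), THF, −78 to −40 °C; then aq. NH4Cl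
Reagents that add atoms: none
Why: Copper-catalysed Grignard opening of the epoxide at its unsubstituted carbon (SN2) is faster at low temperature than addition to the ester and leaves the stereocentre, the future C6, untouched.

Step 2
Reactants: 3 methyl (2S)-2-hydroxy-4-methylpent-4-enoate
Product: 4 methyl (2S)-2-[(tert-butyldimethylsilyl)oxy]-4-methylpent-4-enoate
Conditions: TBSCl, imidazole, DMF, rt
Reagents that add atoms: tert-butyldimethylsilyl chloride, CC(C)(C)[Si](C)(C)Cl
Why: Imidazole-promoted silylation of a secondary α-hydroxy ester is routine, and the bulky silyl ether later shields one face of the dienone.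

Step 3
Reactants: 4 methyl (2S)-2-[(tert-butyldimethylsilyl)oxy]-4-methylpent-4-enoate
Product: 5 (2S)-2-[(tert-butyldimethylsilyl)oxy]-4-methylpent-4-enal
Conditions: i-Bu2AlH (1.1 equiv), CH2Cl2, −78 °C; then MeOH, aq. potassium sodium tartrate
Reagents that add atoms: none
Why: Partial reduction of an α-silyloxy ester with i-Bu2AlH stops at the tetrahedral aluminium hemiacetal, which releases the aldehyde only on work-up and does not epimerise the α-centre.

Step 4
Reactants: 5 (2S)-2-[(tert-butyldimethylsilyl)oxy]-4-methylpent-4-enal; 6 ethyl 2-[bis(2,2,2-trifluoroethoxy)phosphoryl]propanoate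
Product: 7 ethyl (2Z,4S)-4-[(tert-butyldimethylsilyl)oxy]-2,6-dimethylhepta-2,6-dienoate
Conditions: KN(SiMe3)2, 18-crown-6, THF, −78 °C
Reagents that add atoms: none
Why: In the Still–Gennari olefination the electron-poor phosphonate eliminates rapidly from the kinetic adduct and should give the Z-trisubstituted enoate, in which the ester carbon (C10) and C6 are cis as the ring requires.

Step 5
Reactants: 7 ethyl (2Z,4S)-4-[(tert-butyldimethylsilyl)oxy]-2,6-dimethylhepta-2,6-dienoate
Product: 8 (2Z,4S)-4-[(tert-butyldimethylsilyl)oxy]-N-methoxy-N,2,6-trimethylhepta-2,6-dienamide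
Conditions: MeNH(OMe)·HCl, i-PrMgCl, THF, −20 to 0 °C; then aq. NH4Cl
Reagents that add atoms: N,O-dimethylhydroxylamine hydrochloride, CNOC.Cl
Why: Weinreb amide formation with ClMgN(OMe)Me generated in the flask is a direct acyl substitution that does not disturb the Z-alkene or the silyl ether.

Step 6
Reactants: 8 (2Z,4S)-4-[(tert-butyldimethylsilyl)oxy]-N-methoxy-N,2,6-trimethylhepta-2,6-dienamide; 9 vinylmagnesium bromide
Product: 10 (4Z,6S)-6-[(tert-butyldimethylsilyl)oxy]-4,8-dimethylnona-1,4,8-trien-3-one
Conditions: THF, −78 to 0 °C; then cold 1 M HCl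
Reagents that add atoms: none
Why: In the Weinreb ketone synthesis the chelated tetrahedral adduct resists a second addition and releases the vinyl ketone only on the acidic quench, which also protonates the liberated amine and prevents its conjugate addition.

Step 7
Reactants: 10 (4Z,6S)-6-[(tert-butyldimethylsilyl)oxy]-4,8-dimethylnona-1,4,8-trien-3-one
Product: 11 (5S)-5-[(tert-butyldimethylsilyl)oxy]-3,7-dimethylcyclohepta-2,6-dien-1-one
Conditions: second-generation Grubbs catalyst (5 mol%), CH2Cl2 (5 mM), 40 °C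
Reagents that add atoms: none
Why: Ring-closing metathesis between the vinyl ketone and the 1,1-disubstituted alkene forms C8=C9 with loss of ethylene, helped by the Z-configured C1=C5 alkene that holds the two termini close.

Step 8
Reactants: 12 isobutyraldehyde; 13 propane-1,3-dithiol
Product: 14 2-(propan-2-yl)-1,3-dithiane
Conditions: BF3·OEt2 (cat.), CH2Cl2, 0 °C to rt
Reagents that add atoms: none
Why: Lewis-acid-catalysed dithioacetalisation of an aldehyde is the standard preparation of 2-alkyl-1,3-dithianes.

Step 9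
Reactants: 14 2-(propan-2-yl)-1,3-dithiane; 11 (5S)-5-[(tert-butyldimethylsilyl)oxy]-3,7-dimethylcyclohepta-2,6-dien-1-one; 15 acetaldehyde
Product: 18 (5S,6S,7R)-5-[(tert-butyldimethylsilyl)oxy]-7-(1-hydroxyethyl)-3,7-dimethyl-6-[2-(propan-2-yl)-1,3-dithian-2-yl]cyclohept-2-en-1-one, via 2-lithio-2-isopropyl-1,3-dithiane 16 (not isolated), via lithium dienolate 17 (not isolated)
Conditions: t-BuLi, THF/HMPA (10:1), −78 °C; then 11, −78 °C; then 15 (excess), −78 °C; AcOH quench at −78 °C
Reagents that add atoms: none
Why: The dithiane carbanion 16, a solvent-separated ion pair in THF/HMPA, adds in conjugate fashion to C5 of the enone C10(=O)–C1(Me)=C5, and the cross-conjugated dienolate 17 then adds through C1 to acetaldehyde, so that C4–C5 and C1–C2 form in one flask. The closest known reaction type is the tandem conjugate addition–aldol (three-component) coupling of sulfur-stabilised acyl-anion equivalents with cyclic enones. No ring is closed. C5 is controlled by the C6 silyloxy group, the nucleophile entering the ring face anti to it; C1 is controlled by C5, the aldehyde approaching the enolate face opposite the bulky dithianyl group, which places C2 trans to C4 as the trans ring fusion demands, while the C2 carbinol centre is uncontrolled and is erased in step 10. The step needs 1,4- over 1,2-addition, secured by HMPA and the soft carbanion, and attack at C5 and not at C8, secured by the methyl group that makes C8 a fully substituted β-carbon. Low temperature and the cold acidic quench are meant to suppress γ-deprotonation of the dienone and retro-aldol loss of acetaldehyde.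

Step 10
Reactants: 18 (5S,6S,7R)-5-[(tert-butyldimethylsilyl)oxy]-7-(1-hydroxyethyl)-3,7-dimethyl-6-[2-(propan-2-yl)-1,3-dithian-2-yl]cyclohept-2-en-1-one
Product: 19 (5S,6S,7R)-7-acetyl-5-[(tert-butyldimethylsilyl)oxy]-3,7-dimethyl-6-[2-(propan-2-yl)-1,3-dithian-2-yl]cyclohept-2-en-1-one
Conditions: Dess–Martin periodinane, NaHCO3, CH2Cl2, 0 °C to rt
Reagents that add atoms: none
Why: Dess–Martin oxidation of the secondary carbinol under buffered anhydrous conditions leaves the thioacetal, silyl ether and enone intact and removes the uncontrolled C2 centre, so both epimers of 18 converge.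

Step 11
Reactants: 19 (5S,6S,7R)-7-acetyl-5-[(tert-butyldimethylsilyl)oxy]-3,7-dimethyl-6-[2-(propan-2-yl)-1,3-dithian-2-yl]cyclohept-2-en-1-one
Product: 20 (5S,6S,7R)-7-acetyl-5-[(tert-butyldimethylsilyl)oxy]-3,7-dimethyl-6-(2-methylpropanoyl)cyclohept-2-en-1-one
Conditions: MeI, CaCO3, MeCN/H2O (9:1), 45 °C
Reagents that add atoms: water, O
Why: Alkylative dithiane hydrolysis (S-methylation, opening to a thionium ion, capture by water) runs near neutrality under CaCO3 buffering and tolerates the silyl ether, the enone and the non-enolisable 1,3-diketone.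

Step 12
Reactants: 20 (5S,6S,7R)-7-acetyl-5-[(tert-butyldimethylsilyl)oxy]-3,7-dimethyl-6-(2-methylpropanoyl)cyclohept-2-en-1-one
Product: 21 (1R,4R,5S,6S)-6-[(tert-butyldimethylsilyl)oxy]-4-hydroxydauc-8-ene-2,10-dione
Conditions: LiN(SiMe3)2 (1.05 equiv), THF, −78 to −40 °C; AcOH quench
Reagents that add atoms: none
Why: Kinetic deprotonation occurs at the acetyl methyl group, the only unhindered α-position, and the enolate closes the five-membered ring by intramolecular aldol addition (5-exo-trig) to the C4 ketone with the isopropyl group on the face of C5–H, away from C6 and the C1 methyl, which puts the C4 hydroxyl cis to the angular methyl.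

Step 13
Reactants: 21 (1R,4R,5S,6S)-6-[(tert-butyldimethylsilyl)oxy]-4-hydroxydauc-8-ene-2,10-dione
Product: 22 (1R,2S,4R,5S,6S)-6-[(tert-butyldimethylsilyl)oxy]-2,4-dihydroxydauc-8-en-10-one
Conditions: Me4NBH(OAc)3, MeCN/AcOH (1:1), −40 to −20 °C
Reagents that add atoms: none
Why: In this hydroxyl-directed (Saksena–Evans) reduction the C4 hydroxyl binds boron and delivers hydride to its own face of the C2 carbonyl, giving the 2,4-trans diol, while the conjugated, neopentyl C10 ketone, which has no β-hydroxyl at the outset, should react more slowly.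

Step 14
Reactants: 22 (1R,2S,4R,5S,6S)-6-[(tert-butyldimethylsilyl)oxy]-2,4-dihydroxydauc-8-en-10-one
Product: 23 (1R,2S,4R,5S,6S)-2-acetoxy-6-[(tert-butyldimethylsilyl)oxy]-4-hydroxydauc-8-en-10-one
Conditions: Ac2O, pyridine, DMAP (cat.), CH2Cl2, 0 °C to rt
Reagents that add atoms: acetic anhydride, CC(=O)OC(C)=O
Why: Nucleophile-catalysed acetylation takes the secondary C2 hydroxyl, whereas the tertiary C4 hydroxyl is too hindered to react under these conditions.

Step 15
Reactants: 23 (1R,2S,4R,5S,6S)-2-acetoxy-6-[(tert-butyldimethylsilyl)oxy]-4-hydroxydauc-8-en-10-one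
Product: 24 (1S,2S,4R,5S,6S,10S)-2-acetoxy-6-[(tert-butyldimethylsilyl)oxy]dauc-8-ene-4,10-diol
Conditions: NaBH4, CeCl3·7H2O, MeOH, −78 to −40 °C
Reagents that add atoms: none
Why: Luche reduction gives clean 1,2-reduction of the enone, and the small hydride should attack C10 axially, anti to the axial angular methyl on C1, so that the new hydroxyl is cis to that methyl and anti to the C2 acetate.

Step 16
Reactants: 24 (1S,2S,4R,5S,6S,10S)-2-acetoxy-6-[(tert-butyldimethylsilyl)oxy]dauc-8-ene-4,10-diol
Product: 25 (1R,2S,4R,5S,6S,10S)-2-acetoxy-10-benzoyloxy-6-[(tert-butyldimethylsilyl)oxy]dauc-8-en-4-ol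
Conditions: BzCl, pyridine, DMAP (cat.), CH2Cl2, 0 °C to rt
Reagents that add atoms: benzoyl chloride, O=C(Cl)c1ccccc1
Why: Acylation of the allylic secondary alcohol with an acid chloride under nucleophilic catalysis is routine, and the tertiary C4 hydroxyl again stays free.

Step 17
Reactants: 25 (1R,2S,4R,5S,6S,10S)-2-acetoxy-10-benzoyloxy-6-[(tert-butyldimethylsilyl)oxy]dauc-8-en-4-ol
Product: 26 (1R,2S,4R,5S,6S,10S)-2-acetoxy-10-benzoyloxydauc-8-ene-4,6-diol
Conditions: HF·pyridine, THF/pyridine, 0 °C to rt
Reagents that add atoms: none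
Why: Fluoride-mediated cleavage of the secondary silyl ether under buffered, weakly acidic conditions should cause neither ester migration nor ionisation of the allylic benzoate.

Step 18
Reactants: 26 (1R,2S,4R,5S,6S,10S)-2-acetoxy-10-benzoyloxydauc-8-ene-4,6-diol
Product: 27 (1R,2S,4R,5S,6S,10S)-2-acetoxy-6-angeloyloxy-10-benzoyloxydauc-8-en-4-ol (CNP0248576.1)
Conditions: angelic acid, 2,4,6-trichlorobenzoyl chloride, Et3N, toluene, rt; then 26, 80 °C
Reagents that add atoms: angelic acid, C/C=C(/C)C(=O)O
Why: Yamaguchi-type esterification through the mixed anhydride, run without a nucleophilic catalyst, acylates the secondary C6 hydroxyl without Z-to-E isomerisation to the tiglate and leaves the tertiary C4 hydroxyl untouched.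

Compound list

1 | methyl (2S)-oxirane-2-carboxylate (methyl (S)-glycidate) | COC(=O)[C@@H]1CO1 | starting material
2 | isopropenylmagnesium bromide | CC(=C)[Mg]Br | starting material
3 | methyl (2S)-2-hydroxy-4-methylpent-4-enoate | COC(=O)[C@@H](O)CC(C)=C | intermediate
4 | methyl (2S)-2-[(tert-butyldimethylsilyl)oxy]-4-methylpent-4-enoate | COC(=O)[C@@H](O[Si](C)(C)C(C)(C)C)CC(C)=C | intermediate
5 | (2S)-2-[(tert-butyldimethylsilyl)oxy]-4-methylpent-4-enal | O=C[C@@H](O[Si](C)(C)C(C)(C)C)CC(C)=C | intermediate
6 | ethyl 2-[bis(2,2,2-trifluoroethoxy)phosphoryl]propanoate | CCOC(=O)C(C)P(=O)(OCC(F)(F)F)OCC(F)(F)F | starting material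
7 | ethyl (2Z,4S)-4-[(tert-butyldimethylsilyl)oxy]-2,6-dimethylhepta-2,6-dienoate | CCOC(=O)/C(C)=C\[C@@H](O[Si](C)(C)C(C)(C)C)CC(C)=C | intermediate
8 | (2Z,4S)-4-[(tert-butyldimethylsilyl)oxy]-N-methoxy-N,2,6-trimethylhepta-2,6-dienamide | CON(C)C(=O)/C(C)=C\[C@@H](O[Si](C)(C)C(C)(C)C)CC(C)=C | intermediate
9 | vinylmagnesium bromide | C=C[Mg]Br | starting material
10 | (4Z,6S)-6-[(tert-butyldimethylsilyl)oxy]-4,8-dimethylnona-1,4,8-trien-3-one | C=CC(=O)/C(C)=C\[C@@H](O[Si](C)(C)C(C)(C)C)CC(C)=C | intermediate
11 | (5S)-5-[(tert-butyldimethylsilyl)oxy]-3,7-dimethylcyclohepta-2,6-dien-1-one | CC1=C[C@@H](O[Si](C)(C)C(C)(C)C)CC(C)=CC1=O | intermediate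
12 | isobutyraldehyde | CC(C)C=O | starting material
13 | propane-1,3-dithiol | SCCCS | starting material
14 | 2-(propan-2-yl)-1,3-dithiane | CC(C)C1SCCCS1 | intermediate
15 | acetaldehyde | CC=O | starting material
16 | 2-lithio-2-isopropyl-1,3-dithiane (not isolated) | [Li]C1(C(C)C)SCCCS1 | intermediate
17 | lithium dienolate formed by addition of 16 to C5 of 11 (not isolated) | CC1=C(O[Li])C=C(C)C[C@H](O[Si](C)(C)C(C)(C)C)[C@H]1C2(C(C)C)SCCCS2 | intermediate
18 | (5S,6S,7R)-5-[(tert-butyldimethylsilyl)oxy]-7-(1-hydroxyethyl)-3,7-dimethyl-6-[2-(propan-2-yl)-1,3-dithian-2-yl]cyclohept-2-en-1-one (carbinol centre undefined) | CC(O)[C@]1(C)C(=O)C=C(C)C[C@H](O[Si](C)(C)C(C)(C)C)[C@H]1C2(C(C)C)SCCCS2 | intermediate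
19 | (5S,6S,7R)-7-acetyl-5-[(tert-butyldimethylsilyl)oxy]-3,7-dimethyl-6-[2-(propan-2-yl)-1,3-dithian-2-yl]cyclohept-2-en-1-one | CC(=O)[C@]1(C)C(=O)C=C(C)C[C@H](O[Si](C)(C)C(C)(C)C)[C@H]1C2(C(C)C)SCCCS2 | intermediate
20 | (5S,6S,7R)-7-acetyl-5-[(tert-butyldimethylsilyl)oxy]-3,7-dimethyl-6-(2-methylpropanoyl)cyclohept-2-en-1-one | CC(=O)[C@]1(C)C(=O)C=C(C)C[C@H](O[Si](C)(C)C(C)(C)C)[C@H]1C(=O)C(C)C | intermediate
21 | (1R,4R,5S,6S)-6-[(tert-butyldimethylsilyl)oxy]-4-hydroxydauc-8-ene-2,10-dione (trans-fused) | CC(C)(C)[Si](C)(C)O[C@H]1CC(C)=CC(=O)[C@@]2(C)C(=O)C[C@@](O)(C(C)C)[C@H]12 | intermediate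
22 | (1R,2S,4R,5S,6S)-6-[(tert-butyldimethylsilyl)oxy]-2,4-dihydroxydauc-8-en-10-one | CC(C)(C)[Si](C)(C)O[C@H]1CC(C)=CC(=O)[C@@]2(C)[C@@H](O)C[C@@](O)(C(C)C)[C@H]12 | intermediate
23 | (1R,2S,4R,5S,6S)-2-acetoxy-6-[(tert-butyldimethylsilyl)oxy]-4-hydroxydauc-8-en-10-one | CC(C)(C)[Si](C)(C)O[C@H]1CC(C)=CC(=O)[C@@]2(C)[C@@H](OC(C)=O)C[C@@](O)(C(C)C)[C@H]12 | intermediate
24 | (1S,2S,4R,5S,6S,10S)-2-acetoxy-6-[(tert-butyldimethylsilyl)oxy]dauc-8-ene-4,10-diol | CC(C)(C)[Si](C)(C)O[C@H]1CC(C)=C[C@H](O)[C@@]2(C)[C@@H](OC(C)=O)C[C@@](O)(C(C)C)[C@H]12 | intermediate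
25 | (1R,2S,4R,5S,6S,10S)-2-acetoxy-10-benzoyloxy-6-[(tert-butyldimethylsilyl)oxy]dauc-8-en-4-ol | CC(C)(C)[Si](C)(C)O[C@H]1CC(C)=C[C@H](OC(=O)c2ccccc2)[C@@]2(C)[C@@H](OC(C)=O)C[C@@](O)(C(C)C)[C@H]12 | intermediate
26 | (1R,2S,4R,5S,6S,10S)-2-acetoxy-10-benzoyloxydauc-8-ene-4,6-diol | O[C@H]1CC(C)=C[C@H](OC(=O)c2ccccc2)[C@@]2(C)[C@@H](OC(C)=O)C[C@@](O)(C(C)C)[C@H]12 | intermediate
27 | (1R,2S,4R,5S,6S,10S)-2-acetoxy-6-angeloyloxy-10-benzoyloxydauc-8-en-4-ol (CNP0248576.1) | C/C=C(/C)C(=O)O[C@H]1CC(C)=C[C@H](OC(=O)c2ccccc2)[C@@]2(C)[C@@H](OC(C)=O)C[C@@](O)(C(C)C)[C@H]12 | target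

Total step count: 18. Longest linear sequence: 17 steps (steps 1–7 and 9–18); step 8 is a one-step side branch.

Steps most likely to fail

Step 9. The hindered dithianyl anion may add to the carbonyl instead of C5, or abstract a γ-proton (C7–H or the C8 methyl), which opens a path to loss of silanol and aromatisation. The aldolate may also revert before the quench, or the facial selectivity may be incomplete. Fallback, setting out from 11 and returning at 20: the acyl-anion equivalent is replaced by an alkenyl nucleophile. 2-Bromo-3-methylbut-1-ene and Mg in THF give (3-methylbut-1-en-2-yl)magnesium bromide F1, which is added to 11 under copper catalysis (CuBr·SMe2, THF, −78 °C). The resulting enolate is trapped with acetaldehyde 15 to give (5S,6S,7R)-5-[(tert-butyldimethylsilyl)oxy]-7-(1-hydroxyethyl)-3,7-dimethyl-6-(3-methylbut-1-en-2-yl)cyclohept-2-en-1-one F2, with the same anti-to-silyloxy and trans-trapping preferences expected. Dess–Martin oxidation as in step 10 gives (5S,6S,7R)-7-acetyl-5-[(tert-butyldimethylsilyl)oxy]-3,7-dimethyl-6-(3-methylbut-1-en-2-yl)cyclohept-2-en-1-one F3. Ozonolysis (O3, CH2Cl2/pyridine, −78 °C; then Me2S) should cleave the isolated 1,1-disubstituted alkene, which is far more electron-rich than the enone alkene, and deliver triketone 20.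

Step 12. Enolisation may occur at C5 or at the isopropyl methine instead of the acetyl methyl; a C5 enolate can expel the C6 silyloxy group; the aldol may dehydrate or close to the C4 epimer. Fallback, setting out from 20 and returning at 21: the nucleophile is fixed as a neutral enol silane and the ketone is activated by a Lewis acid, so that no basic alkoxide or competing enolate is present. TMSOTf and Et3N (CH2Cl2, −78 °C) silylate the least hindered methyl ketone to give (5S,6S,7R)-5-[(tert-butyldimethylsilyl)oxy]-3,7-dimethyl-6-(2-methylpropanoyl)-7-[1-(trimethylsilyloxy)ethenyl]cyclohept-2-en-1-one F4. An intramolecular Mukaiyama aldol addition (TiCl4, CH2Cl2, −78 °C) then forms C3–C4, and aqueous work-up returns 21.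

Step 15. Hydride may be delivered to the wrong face of C10, because the C2 acetoxy group on the upper face competes with the angular methyl on the lower face. Fallback, setting out from 22 and returning at 24: an Evans–Tishchenko reduction (SmI2 cat., acetaldehyde 15, THF, −10 °C) replaces steps 14 and 15. The hemiacetal formed at the C2 hydroxyl transfers hydride to C10 from the C2–O face through a cyclic transition state and is itself converted into the C2 acetate, so the C2/C10 anti relationship is fixed by intramolecular delivery. This fallback makes no compound outside the compound list (F0).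

Further compounds

F1 | step 9 | (3-methylbut-1-en-2-yl)magnesium bromide | CC(C)C(=C)[Mg]Br
F2 | step 9 | (5S,6S,7R)-5-[(tert-butyldimethylsilyl)oxy]-7-(1-hydroxyethyl)-3,7-dimethyl-6-(3-methylbut-1-en-2-yl)cyclohept-2-en-1-one | CC(O)[C@]1(C)C(=O)C=C(C)C[C@H](O[Si](C)(C)C(C)(C)C)[C@H]1C(=C)C(C)C
F3 | step 9 | (5S,6S,7R)-7-acetyl-5-[(tert-butyldimethylsilyl)oxy]-3,7-dimethyl-6-(3-methylbut-1-en-2-yl)cyclohept-2-en-1-one | CC(=O)[C@]1(C)C(=O)C=C(C)C[C@H](O[Si](C)(C)C(C)(C)C)[C@H]1C(=C)C(C)C
F4 | step 12 | (5S,6S,7R)-5-[(tert-butyldimethylsilyl)oxy]-3,7-dimethyl-6-(2-methylpropanoyl)-7-[1-(trimethylsilyloxy)ethenyl]cyclohept-2-en-1-one | C=C(O[Si](C)(C)C)[C@]1(C)C(=O)C=C(C)C[C@H](O[Si](C)(C)C(C)(C)C)[C@H]1C(=O)C(C)C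
F0 | step 15 | none | none
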